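Late in a run D is what a flask loses, so I reckoned how much D survives of what the catalyst has fed in by then.

    Z + Q ⇌ E + G (K1 = 20, k1 = 0.67 M⁻¹ s⁻¹)
    D → J (k2 = 3.2 × 10⁻⁴ s⁻¹)
    X + E → D + Z (k3 = 21 M⁻¹ s⁻¹)

| flask | X | Q | Z | time | volume of the second phase over the first |
|---|---|---|---|---|---|
| Sunday's | 20 mM | 26.0 mM | 0.015 mM | 1.0 h | 0.25 |
| Thursday's | 20 mM | 26.0 mM | 0.040 mM | 1.0 h | 0.25 |
| Monday's | 20 mM | 26.0 mM | 0.12 mM | 1.0 h | 0.25 |
| Saturday's | 20 mM | 26.0 mM | 0.40 mM | 1.0 h | 0.25 |

- in the second phase: Q, G; everything else is in the first
- charges count per volume of the first phase; a concentration in a rate is the amount of a species over the volume of its own phase; every rate counts per litre of the first phase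
- "hardly changes" means that all values lie within two and a half points (for a concentration: within two and a half percent of the largest)
- run time (Sunday's): 1.0 h

1. amount of D at the end, in percent of the X charged for Sunday's, Thursday's, Monday's, Saturday's, in this order
2. the shape of the row from first to last (falls, then rises / rises, then falls / falls all the way / hardly changes / rises all the way)

1. First I looked for the concentration that sets the order of the rate. Q sits in the smaller phase, so its own concentration, cQ, was 104 mM, and each Z took up Q at 0.0697 s⁻¹. With X as charged, each E went back to Z at 0.420 s⁻¹, 6.03 times as fast. So I took Z as the resting state and the transfer of Z + Q as the rate-limiting step, pseudo-first-order in Z while cQ holds.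

2. The catalyst charge is the setting that differs between the flasks. Dividing the X charged by the starting transfer rate gave 5.32 h for Sunday's flask. I call this the feed time: the time the catalyst needs to pass the X charged, with Z and Q as charged. It shrinks as the charge grows, to 1.99 h for Thursday's, 0.664 h for Monday's and 0.199 h for Saturday's. X is the limiting reagent, so feeding ends with X.

3. The run time is the other setting, and it acts through the decay of D, whose half-life is 36.1 min. By the feed time I expected Sunday's and Thursday's flasks to be still feeding at 1.0 h, and Monday's and Saturday's to have stopped before it, so in this estimate their D then only decayed. A steady feed with decay gave me 11.2%, 29.8%, 47.5% and 35.5%. For Saturday's flask at 0.500 h it gave 63.2%.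

4. The forecast gave 8.9%, 21.1%, 42.8% and 39.3%, a row that rises, then falls. Its ground for the last step down was that Monday's D “was made later and has had less time to decay”. My row has the same shape, but it stands higher for Sunday's and lower for Saturday's.

5. The flasks gave 8.87%, 20.9%, 42.6% and 39.5%, a row that rises, then falls. Saturday's D stood at 67.6% after 0.500 h and 39.5% after 1.00 h.

In Sunday's flask at 1.00 h, the forward transfer gave Z a half-life of 0.19 min, while the reaction with X gave E a shorter one of 0.032 min. The catalyst there stood 85.3% as Z. By the feed time, Sunday's flask should have used 18.8% of its X and had used 15.1%; Thursday's should have used 50.3% and had used 36.3%. Saturday's flask ended with 15.2% of its catalyst as Z.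

All constants come from no measurement; what happens was integrated by code.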